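**Plan**

1. Retrosynthesis: the C1–C2 bond of the ten-membered carbocycle is cut first and replaced by an O–C(=O) bridge (C1–CO–O–C2), which gives a 12-membered allyl β-keto macrolactone. Then come the lactone C–O bond (acylketene + C2–OH), C4–C5 (alkenylchromium + aldehyde), C8–C9 (vinylogous aldol), and C7–C8 with C11–C13 (Michael/Mannich on a butenolide).
2. Feature used: C1 lies α to C10 (the exocyclic-methylene carbon, a masked ketone) and C2 is the allylic CH2 of the (E)-C3=C4 olefin. C1–C2 is therefore an enolate–allyl bond, and the carbocycle is the 12-membered lactone minus CO2.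
3. Forward: γ-butyrolactone → butenolide → trans-disubstituted lactone (the only ring) → open chain C1–C10 → 12-membered macrolactone → Pd-mediated CO2 extrusion to the ten-membered ring → C10 methylenation, acetate, deprotection.
4. Stereochemistry: C6 is bought; C7 by anti conjugate addition; C8 by 1,3-anti aldol; C5 by Felkin Nozaki–Hiyama–Kishi addition; C1 by the chiral Pd catalyst in the ring contraction; (E)-C3=C4 from syn-hydrozirconation; (Z)-angelate bought.

Key step: step 16

Remark: germacranolide numbering is used for all intermediates (C1 carbinol next to C10; C3=C4 olefin with C15 methyl; C5 acetoxy; C6 lactone O–CH; C7; C8 angelate; C9 CH2; C10/C14 exocyclic methylene; C11/C13 lactone methylene; C12 lactone C=O); the target is then (1S,5S,6R,7S,8S), 3E.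

**Route**

Step 1
Reactants: 1 (R)-5-(hydroxymethyl)dihydrofuran-2(3H)-one
Product: 2 (R)-5-[(tert-butyldiphenylsilyloxy)methyl]dihydrofuran-2(3H)-one
Conditions: TBDPSCl, imidazole, CH2Cl2, 0 °C → rt
Reagents that add atoms: tert-butyl(chloro)diphenylsilane CC(C)(C)[Si](Cl)(c1ccccc1)c1ccccc1
Why: Imidazole-mediated silylation of the primary alcohol; the C6 stereocenter is not touched.

Step 2
Reactants: 2 (R)-5-[(tert-butyldiphenylsilyloxy)methyl]dihydrofuran-2(3H)-one
Product: 4 (R)-5-[(tert-butyldiphenylsilyloxy)methyl]furan-2(5H)-one, via alpha-phenylselanyl lactone 3 (not isolated)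
Conditions: LDA, THF, −78 °C, then PhSeBr; then 30% H2O2, pyridine, CH2Cl2, 0 °C → rt
Reagents that add atoms: none
Why: α-Selenenylation of the lactone enolate followed by selenoxide syn-elimination should give the butenolide without touching the γ-stereocenter C6.

Step 3
Reactants: 4 (R)-5-[(tert-butyldiphenylsilyloxy)methyl]furan-2(5H)-one; 5 1,3-dithiane
Product: 8 all-trans Mannich base lactone (3S,4R,5R), via 2-lithio-1,3-dithiane 6 (not isolated), via lithium lactone enolate 7 (not isolated)
Conditions: 5, n-BuLi, THF, −30 °C; 4, −78 °C; then CH2=NMe2+ I−, −78 → 0 °C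
Reagents that add atoms: N,N-dimethylmethyleneiminium iodide (Eschenmoser's salt) C=[N+](C)C.[I-]
Why: Tandem Michael/Mannich reaction: the dithiane anion (formyl anion equivalent, future C8) should add 1,4 anti to the CH2OSi group, setting C7 trans to C6, and the lithium enolate is then trapped anti to the new C7 substituent by Eschenmoser's salt, which installs the masked C13 methylene.

Step 4
Reactants: 8 all-trans Mannich base lactone with 1,3-dithian-2-yl at C7
Product: 9 (2R,3R,4S)-2-[(tert-butyldiphenylsilyloxy)methyl]-4-[(dimethylamino)methyl]-5-oxotetrahydrofuran-3-carbaldehyde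
Conditions: Hg(ClO4)2·3H2O, CaCO3, THF/H2O, 0 °C; used at once
Reagents that add atoms: water O
Why: Hg(II)-assisted dithioacetal hydrolysis under carbonate buffering should unmask the C8 aldehyde; the all-trans lactone is the thermodynamically preferred C7 epimer, and the β-acyloxy aldehyde is carried on without storage.

Step 5
Reactants: 10 2,2,6-trimethyl-4H-1,3-dioxin-4-one
Product: 11 2,2-dimethyl-6-methylene-4-(trimethylsilyloxy)-6H-1,3-dioxine (silyl dienol ether)
Conditions: LDA, THF, −78 °C; TMSCl
Reagents that add atoms: chlorotrimethylsilane C[Si](C)(C)Cl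
Why: γ-Deprotonation and O-silylation of the dioxinone give the vinylogous acetoacetate nucleophile that carries C9, C10, C1 and the carboxyl carbon.

Step 6
Reactants: 9 C8 aldehyde; 11 silyl dienol ether
Product: 12 all-trans lactone carrying at C7 the (1S)-1-hydroxy-2-(2,2-dimethyl-4-oxo-4H-1,3-dioxin-6-yl)ethyl chain (C8 carbinol, 8S)
Conditions: BF3·OEt2 (2.5 equiv), CH2Cl2, −78 °C; aq. NaHCO3
Reagents that add atoms: none
Why: Vinylogous Mukaiyama aldol at the terminal carbon of the dienol ether forms C8–C9; under non-chelating BF3 conditions the C8 carbinol should arise 1,3-anti to the ring oxygen on C6 (polar Evans-type 1,3-induction with an unhindered acetate-type nucleophile), which is the 8S configuration.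

Step 7
Reactants: 12 C8 alcohol; 13 angelic acid
Product: 15 C8 angelate of 12, via mixed trichlorobenzoic angelic anhydride 14 (not isolated)
Conditions: 13, 2,4,6-Cl3C6H2COCl, Et3N, toluene, rt; then 12, toluene, 60 °C
Reagents that add atoms: none
Why: Yamaguchi esterification through the preformed mixed anhydride should acylate the hindered C8 alcohol with retention at C8 and, without a nucleophilic catalyst, keep the (Z)-geometry of the angelate.

Step 8
Reactants: 15 C8 angelate with CH2NMe2 on C11
Product: 17 α-methylene lactone (6R,7S,8S) with TBDPS ether and dioxinone, via trimethylammonium iodide 16 (not isolated)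
Conditions: MeI, MeCN, rt; then aq. NaHCO3, CH2Cl2, rt
Reagents that add atoms: none
Why: N-Methylation and E1cB (Hofmann-type) loss of trimethylamine from the β-ammonio lactone is the standard unmasking of an α-methylene lactone; it is done after acylation so that no free C8 hydroxyl can add to the new acrylate.

Step 9
Reactants: 17 TBDPS ether
Product: 18 primary C5 alcohol
Conditions: HF·pyridine, pyridine, THF, 0 °C → rt
Reagents that add atoms: none
Why: Buffered fluoride cleavage of the primary silyl ether should leave the angelate, dioxinone and α-methylene lactone intact.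

Step 10
Reactants: 18 primary C5 alcohol
Product: 19 C5 aldehyde
Conditions: Dess–Martin periodinane, NaHCO3, CH2Cl2, 0 °C → rt
Reagents that add atoms: none
Why: Buffered Dess–Martin oxidation gives the α-oxygenated aldehyde under conditions that should not epimerise C6.

Step 11
Reactants: 20 but-2-yn-1-ol
Product: 22 (E)-3-iodobut-2-en-1-ol, via alkenylzirconocene chloride 21 (not isolated)
Conditions: Cp2Zr(H)Cl (2.3 equiv), THF, 0 °C → rt; then I2, 0 °C
Reagents that add atoms: iodine II
Why: Hydrozirconation of the O-zirconated alkynol is syn and should place Zr on C4 (remote from the alkoxide), so iodinolysis with retention gives the (E)-iodide that carries C2, C3, C4 and C15.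

Step 12
Reactants: 19 C5 aldehyde; 22 (E)-3-iodobut-2-en-1-ol
Product: 23 open-chain diol (5S,6R,7S,8S; 3E) with dioxinone terminus
Conditions: CrCl2 (6 equiv), NiCl2 (2 mol %), DMSO, rt
Reagents that add atoms: none
Why: Nozaki–Hiyama–Kishi coupling is chemoselective for the aldehyde and tolerates the free hydroxyl; Felkin–Anh addition anti to the C6–O bond should give the 5,6-anti (5S) allylic alcohol with retention of the (E)-olefin.

Step 13
Reactants: 23 open-chain diol with dioxinone terminus
Product: 25 12-membered β-keto macrolactone (ring C1–CO–O–C2–C3=C4–C5–C6–C7–C8–C9–C10), via acylketene 24 (not isolated)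
Conditions: toluene, 110 °C, slow addition (final 0.5 mM)
Reagents that add atoms: none
Why: Retro-[4+2] loss of acetone gives an acylketene that is captured by the unhindered primary allylic C2 hydroxyl (Boeckman macrolactonisation); the hindered secondary C5 hydroxyl would have to close a strained nine-membered ring.

Step 14
Reactants: 25 12-membered β-keto macrolactone
Product: 26 1-diazo derivative of 25
Conditions: p-ABSA, Et3N, MeCN, 0 °C
Reagents that add atoms: 4-acetamidobenzenesulfonyl azide CC(=O)Nc1ccc(cc1)S(=O)(=O)N=[N+]=[N-]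
Why: Regitz diazo transfer should occur only at C1, the single carbon flanked by two carbonyls.

Step 15
Reactants: 26 α-diazo-β-keto macrolactone
Product: 27 1-(4-methoxybenzyloxy)-β-keto macrolactone (C1 epimers)
Conditions: Rh2(OAc)4 (2 mol %), 4-methoxybenzyl alcohol (10 equiv), CH2Cl2, 40 °C, slow addition of 26
Reagents that add atoms: 4-methoxybenzyl alcohol COc1ccc(CO)cc1
Why: Rh(II)-carbenoid O–H insertion into a large excess of the alcohol installs the C1 oxygen as its PMB ether; the C1 epimer mixture is inconsequential because C1 is enolised in the next step.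

Step 16
Reactants: 27 1-(4-methoxybenzyloxy)-β-keto macrolactone
Product: 28 ten-membered ketone: (1S,5S,6R,7S,8S)-8-angeloyloxy-5-hydroxy-1-(4-methoxybenzyloxy)-10-oxo-14-norgermacra-3E,11(13)-dien-12,6-olide
Conditions: Pd2(dba)3 (5 mol %), t-Bu-PHOX (12.5 mol %; in the antipode that leads to 1S), toluene (1 mM), 30 °C
Reagents that add atoms: none
Why: Proposed new method: Pd(0) should ionise the only allylic ester of 27 (O–C2) to an (E)-η3-allyl(C2–C3–C4)palladium cation paired with the tethered β-keto carboxylate, which loses CO2 to the C10/C1 α-alkoxy enolate; C-allylation of this enolate at the unsubstituted allyl terminus C2 forms C1–C2, so the O–C(=O) bridge is excised and the 12-membered lactone ring contracts to the ten-membered carbocycle. The closest known reaction type is the Tsuji–Saegusa decarboxylative allylation of open-chain allyl β-keto esters (including its enantioselective form with α-oxygenated enolates and PHOX ligands); what is new is that ionisation and recombination take place inside one macrolactone. The only ring closed is the ten-membered carbocycle, by transannular enolate C-alkylation at the terminal carbon of the allyl unit (exo with respect to the allyl system), while the lactone ring is opened in the same event. The new stereocenter C1 is set in this bond formation: both C1 epimers of 27 converge on one enolate, whose face is selected by the chiral P,N-ligand on palladium (catalyst control, ligand antipode matched to the substrate), the remote ring stereocenters being at most reinforcing. The step needs C2 over C4 attack (C4 is fully substituted and would give an eight-membered ring), C- over O-allylation, intra- over intermolecular recombination (1 mM, non-polar solvent, tight ion pair) and retention of the E olefin (syn/anti exchange would need η1-Pd at tertiary C4), and no second ionisation can occur because C5 carries a free hydroxyl and not an ester.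

Step 17
Reactants: 28 ten-membered C10 ketone
Product: 29 (1S,5S,6R,7S,8S)-8-angeloyloxy-5-hydroxy-1-(4-methoxybenzyloxy)germacra-3E,10(14),11(13)-trien-12,6-olide
Conditions: Zn, CH2Br2, TiCl4 (Takai–Lombardo reagent), THF/CH2Cl2, 0 °C → rt
Reagents that add atoms: dibromomethane BrCBr
Why: Takai–Lombardo methylenation converts the C10 ketone into the exocyclic C10=C14 methylene under non-basic conditions that should neither epimerise the α-alkoxy center C1 nor touch the ester and lactone carbonyls.

Step 18
Reactants: 29 C5 alcohol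
Product: 30 5-O-acetate of 29
Conditions: Ac2O, pyridine, DMAP (cat.), CH2Cl2, 0 °C → rt
Reagents that add atoms: acetic anhydride CC(=O)OC(C)=O
Why: Standard acetylation of the only free hydroxyl (C5).

Step 19
Reactants: 30 1-O-PMB ether
Product: 31 target, (1S,5S,6R,7S,8S)-5-acetoxy-8-angeloyloxy-1-hydroxygermacra-3E,10(14),11(13)-trien-12,6-olide
Conditions: DDQ, CH2Cl2/pH 7 buffer (10:1), 0 °C
Reagents that add atoms: none
Why: Oxidative PMB ether cleavage with DDQ in wet, buffered CH2Cl2 should free the C1 allylic alcohol without affecting the acetate, the angelate or the three alkenes.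

**Compound list**

1 | (R)-5-(hydroxymethyl)dihydrofuran-2(3H)-one | O=C1CC[C@H](CO)O1 | starting material
2 | (R)-5-[(tert-butyldiphenylsilyloxy)methyl]dihydrofuran-2(3H)-one | O=C1CC[C@H](CO[Si](c2ccccc2)(c2ccccc2)C(C)(C)C)O1 | intermediate
3 | (5R)-5-[(tert-butyldiphenylsilyloxy)methyl]-3-(phenylselanyl)dihydrofuran-2(3H)-one (C3 epimers) | O=C1C([Se]c2ccccc2)C[C@H](CO[Si](c2ccccc2)(c2ccccc2)C(C)(C)C)O1 | intermediate
4 | (R)-5-[(tert-butyldiphenylsilyloxy)methyl]furan-2(5H)-one | O=C1C=C[C@H](CO[Si](c2ccccc2)(c2ccccc2)C(C)(C)C)O1 | intermediate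
5 | 1,3-dithiane | C1CSCSC1 | starting material
6 | 2-lithio-1,3-dithiane | [Li]C1SCCCS1 | intermediate
7 | lithium enolate of (4R,5R)-5-[(tert-butyldiphenylsilyloxy)methyl]-4-(1,3-dithian-2-yl)dihydrofuran-2(3H)-one | C1=C(O[Li])O[C@@H](CO[Si](c2ccccc2)(c2ccccc2)C(C)(C)C)[C@@H]1C1SCCCS1 | intermediate
8 | (3S,4R,5R)-5-[(tert-butyldiphenylsilyloxy)methyl]-3-[(dimethylamino)methyl]-4-(1,3-dithian-2-yl)dihydrofuran-2(3H)-one (3,4-trans, 4,5-trans) | CN(C)C[C@H]1C(=O)O[C@@H](CO[Si](c2ccccc2)(c2ccccc2)C(C)(C)C)[C@@H]1C1SCCCS1 | intermediate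
9 | (2R,3R,4S)-2-[(tert-butyldiphenylsilyloxy)methyl]-4-[(dimethylamino)methyl]-5-oxotetrahydrofuran-3-carbaldehyde | CN(C)C[C@H]1C(=O)O[C@@H](CO[Si](c2ccccc2)(c2ccccc2)C(C)(C)C)[C@@H]1C=O | intermediate
10 | 2,2,6-trimethyl-4H-1,3-dioxin-4-one | CC1=CC(=O)OC(C)(C)O1 | starting material
11 | 2,2-dimethyl-6-methylene-4-(trimethylsilyloxy)-6H-1,3-dioxine | C=C1C=C(O[Si](C)(C)C)OC(C)(C)O1 | intermediate
12 | all-trans lactone of 8 type with the (1S)-1-hydroxy-2-(2,2-dimethyl-4-oxo-4H-1,3-dioxin-6-yl)ethyl chain at C7 (8S alcohol) | CN(C)C[C@H]1C(=O)O[C@@H](CO[Si](c2ccccc2)(c2ccccc2)C(C)(C)C)[C@@H]1[C@@H](O)CC1=CC(=O)OC(C)(C)O1 | intermediate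
13 | angelic acid, (Z)-2-methylbut-2-enoic acid | C/C=C(/C)C(=O)O | starting material
14 | angelic 2,4,6-trichlorobenzoic anhydride | C/C=C(/C)C(=O)OC(=O)c1c(Cl)cc(Cl)cc1Cl | intermediate
15 | 8-O-angelate of 12 | CN(C)C[C@H]1C(=O)O[C@@H](CO[Si](c2ccccc2)(c2ccccc2)C(C)(C)C)[C@@H]1[C@@H](OC(=O)/C(C)=C\C)CC1=CC(=O)OC(C)(C)O1 | intermediate
16 | N-methyl quaternary ammonium iodide of 15 | C[N+](C)(C)C[C@H]1C(=O)O[C@@H](CO[Si](c2ccccc2)(c2ccccc2)C(C)(C)C)[C@@H]1[C@@H](OC(=O)/C(C)=C\C)CC1=CC(=O)OC(C)(C)O1.[I-] | intermediate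
17 | (6R,7S,8S) α-methylene-γ-butyrolactone with CH2OTBDPS on C6 and the 8-angeloyloxy dioxinone chain on C7 (6,7-trans) | C=C1C(=O)O[C@@H](CO[Si](c2ccccc2)(c2ccccc2)C(C)(C)C)[C@@H]1[C@@H](OC(=O)/C(C)=C\C)CC1=CC(=O)OC(C)(C)O1 | intermediate
18 | primary C5 alcohol from 17 | C=C1C(=O)O[C@@H](CO)[C@@H]1[C@@H](OC(=O)/C(C)=C\C)CC1=CC(=O)OC(C)(C)O1 | intermediate
19 | C5 aldehyde from 18 | C=C1C(=O)O[C@@H](C=O)[C@@H]1[C@@H](OC(=O)/C(C)=C\C)CC1=CC(=O)OC(C)(C)O1 | intermediate
20 | but-2-yn-1-ol | CC#CCO | starting material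
21 | (E)-alkenylzirconocene chloride of O-zirconated but-2-en-1-ol (Zr on the methyl-bearing carbon) | C/C(=C\CO[Zr](Cl)(C1C=CC=C1)C1C=CC=C1)[Zr](Cl)(C1C=CC=C1)C1C=CC=C1 | intermediate
22 | (E)-3-iodobut-2-en-1-ol | C/C(I)=C\CO | intermediate
23 | open-chain diol (5S,6R,7S,8S; 3E): C2 and C5 hydroxyls, 8-angelate, 12,6-olide, dioxinone terminus | C=C1C(=O)O[C@@H]([C@@H](O)/C(C)=C/CO)[C@@H]1[C@@H](OC(=O)/C(C)=C\C)CC1=CC(=O)OC(C)(C)O1 | intermediate
24 | acylketene from 23 (C10 ketone, C1=C=O) | C=C1C(=O)O[C@@H]([C@@H](O)/C(C)=C/CO)[C@@H]1[C@@H](OC(=O)/C(C)=C\C)CC(=O)C=C=O | intermediate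
25 | 12-membered β-keto macrolactone (5S,6R,7S,8S; 3E), 5-OH free | C=C1C(=O)O[C@@H]2[C@@H]1[C@@H](OC(=O)/C(C)=C\C)CC(=O)CC(=O)OC/C=C(\C)[C@@H]2O | intermediate
26 | 1-diazo-β-keto macrolactone | C=C1C(=O)O[C@@H]2[C@@H]1[C@@H](OC(=O)/C(C)=C\C)CC(=O)C(=[N+]=[N-])C(=O)OC/C=C(\C)[C@@H]2O | intermediate
27 | 1-(4-methoxybenzyloxy)-β-keto macrolactone (C1 epimers) | C=C1C(=O)O[C@@H]2[C@@H]1[C@@H](OC(=O)/C(C)=C\C)CC(=O)C(OCc1ccc(OC)cc1)C(=O)OC/C=C(\C)[C@@H]2O | intermediate
28 | (1S,5S,6R,7S,8S)-8-angeloyloxy-5-hydroxy-1-(4-methoxybenzyloxy)-10-oxo-14-norgermacra-3E,11(13)-dien-12,6-olide | C=C1C(=O)O[C@@H]2[C@@H]1[C@@H](OC(=O)/C(C)=C\C)CC(=O)[C@@H](OCc1ccc(OC)cc1)C/C=C(\C)[C@@H]2O | intermediate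
29 | (1S,5S,6R,7S,8S)-8-angeloyloxy-5-hydroxy-1-(4-methoxybenzyloxy)germacra-3E,10(14),11(13)-trien-12,6-olide | C=C1C(=O)O[C@@H]2[C@@H]1[C@@H](OC(=O)/C(C)=C\C)CC(=C)[C@@H](OCc1ccc(OC)cc1)C/C=C(\C)[C@@H]2O | intermediate
30 | 5-O-acetate of 29 | C=C1C(=O)O[C@@H]2[C@@H]1[C@@H](OC(=O)/C(C)=C\C)CC(=C)[C@@H](OCc1ccc(OC)cc1)C/C=C(\C)[C@@H]2OC(C)=O | intermediate
31 | (1S,5S,6R,7S,8S)-5-acetoxy-8-angeloyloxy-1-hydroxygermacra-3E,10(14),11(13)-trien-12,6-olide | C=C1C(=O)O[C@@H]2[C@@H]1[C@@H](OC(=O)/C(C)=C\C)CC(=C)[C@@H](O)C/C=C(\C)[C@@H]2OC(C)=O | target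

**Step count and risks**

Total steps: 19. Longest linear sequence: 17 (steps 1–4, 6–10, 12–19).

Steps most likely to fail:

Step 16 (Proposed new method). After ionisation and decarboxylation, the tethered allyl cation and enolate may recombine between molecules (oligomers) or at oxygen instead of closing the strained ten-membered ring. The fallback uses known chemistry, sets out from 27 and is a direct macrocyclisation rather than a ring contraction. DMAP-catalysed transesterification of the β-keto lactone with 2-(trimethylsilyl)ethanol (toluene, 90 °C) opens the ring to the seco 2-(trimethylsilyl)ethyl β-keto ester F1. The primary allylic hydroxyl is converted selectively into its methyl carbonate (ClCO2Me, pyridine, −20 °C) to give the carbonate F2. A Trost-type intramolecular allylic alkylation (Pd(PPh3)4, THF, high dilution; the released methoxide is the base) forms C1–C2 and gives the ten-membered β-keto ester F3 with a quaternary C1. TASF in DMF then cleaves the silylethyl ester, the β-keto acid loses CO2, and the route is rejoined at 28; C1 arises there by protonation, so the epimers are separated and the wrong one is re-equilibrated with DBU.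

Step 6. Facial selectivity at C8 may be poor, because both ring carbons that flank the aldehyde carry trans substituents and the 1,3-induction from the lactone oxygen is weak. The fallback sets out from 12 as obtained (epimer mixture): the 8R alcohol F4 is separated and esterified with angelic acid 13 under Mitsunobu conditions (PPh3, DIAD, toluene, 0 °C). This inverts C8 and gives 15 directly, so both epimers converge on 15 (the 8S alcohol by step 7 with retention, the 8R alcohol by inversion).

Step 15. The rhodium carbenoid may be captured across the ring by the free C5 hydroxyl (transannular O–H insertion) instead of by the external alcohol. The fallback sets out from 25 and masks that hydroxyl: TESCl/imidazole gives the 5-O-triethylsilyl β-keto lactone F5, diazo transfer (p-ABSA, Et3N) gives the silylated diazo lactone F6, and Rh2(OAc)4 with 4-methoxybenzyl alcohol gives the silylated PMB ether F7. HF·pyridine then removes the silyl group and returns the route to 27.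

Further compounds
F1 | step 16 | seco 2-(trimethylsilyl)ethyl 2-(4-methoxybenzyloxy)-3-oxo ester (open chain C1–C10; C2 and C5 hydroxyls free) | C=C1C(=O)O[C@@H]([C@@H](O)/C(C)=C/CO)[C@@H]1[C@@H](OC(=O)/C(C)=C\C)CC(=O)C(OCc1ccc(OC)cc1)C(=O)OCC[Si](C)(C)C
F2 | step 16 | C2 methyl carbonate of F1 | C=C1C(=O)O[C@@H]([C@@H](O)/C(C)=C/COC(=O)OC)[C@@H]1[C@@H](OC(=O)/C(C)=C\C)CC(=O)C(OCc1ccc(OC)cc1)C(=O)OCC[Si](C)(C)C
F3 | step 16 | ten-membered β-keto ester with quaternary C1 (4-methoxybenzyloxy and 2-(trimethylsilyl)ethoxycarbonyl on C1) | C=C1C(=O)O[C@@H]2[C@@H]1[C@@H](OC(=O)/C(C)=C\C)CC(=O)C(OCc1ccc(OC)cc1)(C(=O)OCC[Si](C)(C)C)C/C=C(\C)[C@@H]2O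
F4 | step 6 | C8 epimer of 12 (8R alcohol) | CN(C)C[C@H]1C(=O)O[C@@H](CO[Si](c2ccccc2)(c2ccccc2)C(C)(C)C)[C@@H]1[C@H](O)CC1=CC(=O)OC(C)(C)O1
F5 | step 15 | 5-O-triethylsilyl ether of 25 | C=C1C(=O)O[C@@H]2[C@@H]1[C@@H](OC(=O)/C(C)=C\C)CC(=O)CC(=O)OC/C=C(\C)[C@@H]2O[Si](CC)(CC)CC
F6 | step 15 | 5-O-triethylsilyl ether of the diazo lactone 26 | C=C1C(=O)O[C@@H]2[C@@H]1[C@@H](OC(=O)/C(C)=C\C)CC(=O)C(=[N+]=[N-])C(=O)OC/C=C(\C)[C@@H]2O[Si](CC)(CC)CC
F7 | step 15 | 5-O-triethylsilyl ether of 27 | C=C1C(=O)O[C@@H]2[C@@H]1[C@@H](OC(=O)/C(C)=C\C)CC(=O)C(OCc1ccc(OC)cc1)C(=O)OC/C=C(\C)[C@@H]2O[Si](CC)(CC)CC
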